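The target is a meso 2,5-diaryl-3,4-bis(acetoxymethyl)oxolane, so only relative configuration matters. The plan cuts C2–C3. With C3′ and C4′ tied into a γ-lactone, a rhodium carbene at C3 inserts into the C2–H bond of the ArCH2–O1 ether, a bond that is benzylic, α to O1 and 1,5 to C3. This single operation closes the oxolane ring and forces C3 and C4 cis, the one relationship that cannot be corrected later. The precursor is a 3-diazo-γ-butyrolactone carrying a CH(Ar)OCH2Ar group at C4 (Ar = 3,4-dibenzyloxyphenyl). C2 and C5, both benzylic and α to O1, are afterwards equilibrated by acid to the trans,cis,trans array.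

Key step: step 8

Remark on symmetry: O1 and the centre of the C3–C4 bond lie on a mirror plane (2R,3S,4R,5S, meso), so the compound has no enantiomer and "single enantiomer" is read as "single diastereomer"; chiral intermediates are racemic and one enantiomer is drawn.
Numbering: target numbering (O1, C2–C5; C3′ and C4′ are the CH2 carbons on C3 and C4) is used for all intermediates; Ar = 3,4-bis(benzyloxy)phenyl.
Remark on stereocontrol: C5 cannot be controlled when it is made, and C2 is expected to form with its aryl on the concave face, so neither is relied on. Both are set together in step 11 at the diacetate stage, where the benzylic cation can be diverted neither by loss of an α-carbonyl proton (arylidene lactone) nor by a free hydroxyl (ring-isomeric oxolane).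

Step 1
Reactants: 1 3,4-bis(benzyloxy)benzaldehyde; 2 propane-1,3-dithiol
Product: 3 2-[3,4-bis(benzyloxy)phenyl]-1,3-dithiane
Conditions: BF3·OEt2 (cat.), CH2Cl2, 0 °C → rt
Reagents that add atoms: none
Why: Lewis-acid-catalysed thioacetalisation of an aromatic aldehyde is reliable, leaves aryl benzyl ethers alone and prepares the future C5 for Corey–Seebach umpolung, with no stereocentre formed.

Step 2
Reactants: 3 2-[3,4-bis(benzyloxy)phenyl]-1,3-dithiane; 4 2(5H)-furanone
Product: 7 (±)-4-{2-[3,4-bis(benzyloxy)phenyl]-1,3-dithian-2-yl}dihydrofuran-2(3H)-one, via lithiated dithiane 5 (not isolated), via lithium lactone enolate 6 (not isolated)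
Conditions: n-BuLi, THF, −78 → −20 °C; 4, −78 °C; AcOH
Reagents that add atoms: n-butyllithium, [Li]CCCC (lithium in 5 and 6 only)
Why: The soft, aryl-stabilised dithiane anion undergoes Michael (1,4) addition to the butenolide rather than carbonyl attack, a standard entry to β-substituted lignan lactones, forming C4–C5 and giving C4 as a racemate, which is harmless for a meso target.

Step 3
Reactants: 7 (±)-4-{2-[3,4-bis(benzyloxy)phenyl]-1,3-dithian-2-yl}dihydrofuran-2(3H)-one
Product: 8 (±)-4-[3,4-bis(benzyloxy)benzoyl]dihydrofuran-2(3H)-one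
Conditions: MeI (excess), CaCO3, MeCN–H2O, 45 °C
Reagents that add atoms: water, O
Why: In this alkylative dithiane hydrolysis, S-methylation makes sulfur a leaving group and water captures the aryl-stabilised thionium ion, while the insoluble carbonate keeps the medium neutral so that the β-acyloxy ketone does not eliminate.

Step 4
Reactants: 8 (±)-4-[3,4-bis(benzyloxy)benzoyl]dihydrofuran-2(3H)-one
Product: 9 (±)-4-{[3,4-bis(benzyloxy)phenyl](hydroxy)methyl}dihydrofuran-2(3H)-one (both C5 epimers)
Conditions: NaBH4, CeCl3·7H2O, MeOH–THF, −20 → 0 °C; AcOH at −20 °C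
Reagents that add atoms: none
Why: Luche-type reduction takes the aryl ketone much faster than the lactone in a nearly non-basic medium, which together with the cold acidic quench holds back β-elimination and migration of the lactone onto the new hydroxyl; C4 carries two almost equivalent ring CH2 groups, so no facial bias is claimed, both C5 epimers are carried on, and C5 is fixed only in step 11.

Step 5
Reactants: 10 3,4-bis(benzyloxy)benzyl alcohol
Product: 11 3,4-bis(benzyloxy)benzyl 2,2,2-trichloroacetimidate
Conditions: Cl3CCN, DBU (cat.), CH2Cl2, 0 °C; filtration through Et3N-deactivated silica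
Reagents that add atoms: trichloroacetonitrile, N#CC(Cl)(Cl)Cl
Why: Base-catalysed addition of the alcohol to trichloroacetonitrile (imidate formation) is the standard activation of electron-rich benzylic alcohols of the PMB/DMB type.

Step 6
Reactants: 9 (±)-4-{[3,4-bis(benzyloxy)phenyl](hydroxy)methyl}dihydrofuran-2(3H)-one (both C5 epimers); 11 3,4-bis(benzyloxy)benzyl 2,2,2-trichloroacetimidate
Product: 12 (±)-4-{[3,4-bis(benzyloxy)phenyl][3,4-bis(benzyloxy)benzyloxy]methyl}dihydrofuran-2(3H)-one (both C5 epimers)
Conditions: 11 (1.5 equiv), La(OTf)3 (5 mol %), toluene, 0 °C → rt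
Reagents that add atoms: none
Why: Acid-catalysed trichloroacetimidate benzylation transfers the dialkoxybenzyl group to the C5 hydroxyl and so forms O1–C2 without base, which avoids alkoxide-driven lactone migration, and without hydride, which avoids the deoxygenation that threatens a reductive etherification of so electron-rich an aryl ketone.

Step 7
Reactants: 12 (±)-4-{[3,4-bis(benzyloxy)phenyl][3,4-bis(benzyloxy)benzyloxy]methyl}dihydrofuran-2(3H)-one (both C5 epimers)
Product: 15 (±)-3-diazo-4-{[3,4-bis(benzyloxy)phenyl][3,4-bis(benzyloxy)benzyloxy]methyl}dihydrofuran-2(3H)-one (both C5 epimers), via lithium enolate 13 (not isolated), via trifluoroacetyl lactone 14 (not isolated)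
Conditions: LiHMDS, THF, −78 °C; CF3CO2CH2CF3; AcOH; then MsN3, Et3N, H2O (1 equiv), MeCN, rt
Reagents that add atoms: lithium hexamethyldisilazide, [Li]N([Si](C)(C)C)[Si](C)(C)C (lithium in 13 only); 2,2,2-trifluoroethyl trifluoroacetate, O=C(OCC(F)(F)F)C(F)(F)F (CF3CO in 14 only); methanesulfonyl azide, CS(=O)(=O)N=[N+]=[N-]
Why: In this deacylative Regitz diazo transfer the lactone is deprotonated at C3, its only acidic site, C-trifluoroacetylated, and the activated dicarbonyl 14 accepts N2 from the sulfonyl azide with loss of the trifluoroacetyl group, the established way to α-diazo lactones.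

Step 8
Reactants: 15 (±)-3-diazo-4-{[3,4-bis(benzyloxy)phenyl][3,4-bis(benzyloxy)benzyloxy]methyl}dihydrofuran-2(3H)-one (both C5 epimers)
Product: 16 (±)-cis-fused 4,6-bis[3,4-bis(benzyloxy)phenyl]tetrahydro-1H,3H-furo[3,4-c]furan-1-one (H-3a and H-6a cis; epimers at ring position 4 = C5 and ring position 6 = C2)
Conditions: Rh2(O2CtBu)4 (1 mol %), CH2Cl2, 4 Å MS, 0 °C, slow addition of 15 at high dilution
Reagents that add atoms: none
Why: Rh(II) expels N2 from 15 and the resulting electrophilic lactone carbene at C3 takes up the hydridic C2–H bond in a concerted but asynchronous three-centre insertion, hydride character running ahead of C2–C3 bonding, after which the catalyst is released. The closest known reaction type is the Rh(II)-carboxylate-catalysed 1,5 C–H insertion of α-diazo esters and α-diazo-γ-butyrolactones next to an ether oxygen, including benzylic ethers, which gives 2-substituted oxolanes. The oxolane ring (C3–C4–C5–O1–C2) closes in the 1,5 mode through a five-membered cyclic transition state annulated to the lactone. C3 is controlled by the tether, since C2 can reach only the carbene face on which C5 stands, so either C5 epimer gives the cis-fused bicyclo[3.3.0] lactone with C3′ cis to C4′. C2 is controlled by the catalyst, the aryl group turning away from the carboxylate wall and therefore probably onto the concave face (cis to C3′), an outcome that is not relied on because step 11 resets this centre. The step needs insertion to outrun the 1,2-hydride shift from C4 (butenolide), attack on the C5 aryl ring and carbene dimerisation, which the double activation of C2–H, the donating and bulky pivalate ligands, the low temperature and slow addition at high dilution are chosen to secure.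

Step 9
Reactants: 16 (±)-cis-fused 4,6-bis[3,4-bis(benzyloxy)phenyl]tetrahydro-1H,3H-furo[3,4-c]furan-1-one (C2/C5 epimers)
Product: 17 {2,5-bis[3,4-bis(benzyloxy)phenyl]oxolane-3,4-diyl}dimethanol (3,4-cis; C2/C5 epimers)
Conditions: LiAlH4, THF, 0 °C; Fieser work-up
Reagents that add atoms: none
Why: Hydride reduction of a γ-lactone to the 1,4-diol touches neither the ethers nor C3 and C4, so C3′ and C4′ emerge as cis CH2OH groups, and the basic work-up avoids acid, under which a free hydroxyl could capture a C2 or C5 cation and give a ring-isomeric oxolane.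

Step 10
Reactants: 17 {2,5-bis[3,4-bis(benzyloxy)phenyl]oxolane-3,4-diyl}dimethanol (3,4-cis; C2/C5 epimers)
Product: 18 {2,5-bis[3,4-bis(benzyloxy)phenyl]oxolane-3,4-diyl}dimethanediyl diacetate (3,4-cis; C2/C5 epimers)
Conditions: Ac2O, pyridine, DMAP (cat.), CH2Cl2, rt
Reagents that add atoms: acetic anhydride, CC(=O)OC(C)=O
Why: DMAP-catalysed acylation of two primary alcohols is unproblematic, installs the acetates of the target and removes the internal nucleophiles before the acid step.

Step 11
Reactants: 18 {2,5-bis[3,4-bis(benzyloxy)phenyl]oxolane-3,4-diyl}dimethanediyl diacetate (3,4-cis; C2/C5 epimers)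
Product: 19 meso-(2R,3S,4R,5S)-{2,5-bis[3,4-bis(benzyloxy)phenyl]oxolane-3,4-diyl}dimethanediyl diacetate (2,3-trans, 3,4-cis, 4,5-trans)
Conditions: BF3·OEt2 (0.5 equiv), dry CH2Cl2, −20 → 0 °C until the isomer distribution is constant; Et3N
Reagents that add atoms: none
Why: Lewis-acid-promoted benzylic epimerisation, well known for 2,5-diaryl tetrahydrofuran lignans, reversibly breaks C2–O1 or C5–O1 to a p-alkoxybenzyl cation and recloses, so only C2 and C5 equilibrate, and with C3 and C4 locked cis the isomer with each aryl trans to its neighbouring CH2OAc avoids any further cis-vicinal contact and should be the thermodynamic sink.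

Step 12
Reactants: 19 meso-(2R,3S,4R,5S)-{2,5-bis[3,4-bis(benzyloxy)phenyl]oxolane-3,4-diyl}dimethanediyl diacetate
Product: 20 meso-(2R,3S,4R,5S)-{2,5-bis(3,4-dihydroxyphenyl)oxolane-3,4-diyl}dimethanediyl diacetate (target)
Conditions: H2 (1 atm), 10% Pd/C, EtOAc, rt, stopped after uptake of 4 equiv H2; filtration under Ar
Reagents that add atoms: none
Why: Catalytic hydrogenolysis cleaves the four unhindered aryl benzyl ethers far faster than the hindered dialkyl-type C2–O1 and C5–O1 bonds when run at 1 atm in an aprotic solvent and stopped at the calculated uptake, the usual last step for phenolic tetrahydrofuran lignans, and the neutral medium leaves the acetates and all four stereocentres untouched.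

Compound list
1 | 3,4-bis(benzyloxy)benzaldehyde | O=Cc1ccc(OCc2ccccc2)c(OCc2ccccc2)c1 | starting material
2 | propane-1,3-dithiol | SCCCS | starting material
3 | 2-[3,4-bis(benzyloxy)phenyl]-1,3-dithiane | C1CSC(SC1)c2ccc(OCc3ccccc3)c(OCc3ccccc3)c2 | intermediate
4 | 2(5H)-furanone | O=C1C=CCO1 | starting material
5 | 2-lithio-2-[3,4-bis(benzyloxy)phenyl]-1,3-dithiane (not isolated) | [Li]C1(SCCCS1)c2ccc(OCc3ccccc3)c(OCc3ccccc3)c2 | intermediate
6 | lithium enolate of 7 (racemic, not isolated) | [Li]OC1=C[C@H](CO1)C2(SCCCS2)c3ccc(OCc4ccccc4)c(OCc4ccccc4)c3 | intermediate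
7 | (±)-4-{2-[3,4-bis(benzyloxy)phenyl]-1,3-dithian-2-yl}dihydrofuran-2(3H)-one | O=C1OC[C@@H](C1)C2(SCCCS2)c3ccc(OCc4ccccc4)c(OCc4ccccc4)c3 | intermediate
8 | (±)-4-[3,4-bis(benzyloxy)benzoyl]dihydrofuran-2(3H)-one | O=C1OC[C@@H](C1)C(=O)c2ccc(OCc3ccccc3)c(OCc3ccccc3)c2 | intermediate
9 | (±)-4-{[3,4-bis(benzyloxy)phenyl](hydroxy)methyl}dihydrofuran-2(3H)-one, both C5 epimers | O=C1OC[C@@H](C1)C(O)c2ccc(OCc3ccccc3)c(OCc3ccccc3)c2 | intermediate
10 | 3,4-bis(benzyloxy)benzyl alcohol | OCc1ccc(OCc2ccccc2)c(OCc2ccccc2)c1 | starting material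
11 | 3,4-bis(benzyloxy)benzyl 2,2,2-trichloroacetimidate | N=C(OCc1ccc(OCc2ccccc2)c(OCc2ccccc2)c1)C(Cl)(Cl)Cl | intermediate
12 | (±)-4-{[3,4-bis(benzyloxy)phenyl][3,4-bis(benzyloxy)benzyloxy]methyl}dihydrofuran-2(3H)-one, both C5 epimers | O=C1OC[C@@H](C1)C(c2ccc(OCc3ccccc3)c(OCc3ccccc3)c2)OCc2ccc(OCc3ccccc3)c(OCc3ccccc3)c2 | intermediate
13 | lithium enolate of 12 (not isolated) | [Li]OC1=C[C@H](CO1)C(c2ccc(OCc3ccccc3)c(OCc3ccccc3)c2)OCc2ccc(OCc3ccccc3)c(OCc3ccccc3)c2 | intermediate
14 | 3-trifluoroacetyl derivative of 12, C3 unassigned (not isolated) | O=C1OC[C@@H](C1C(=O)C(F)(F)F)C(c2ccc(OCc3ccccc3)c(OCc3ccccc3)c2)OCc2ccc(OCc3ccccc3)c(OCc3ccccc3)c2 | intermediate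
15 | (±)-3-diazo-4-{[3,4-bis(benzyloxy)phenyl][3,4-bis(benzyloxy)benzyloxy]methyl}dihydrofuran-2(3H)-one, both C5 epimers (key-step precursor) | O=C1OC[C@@H](C1=[N+]=[N-])C(c2ccc(OCc3ccccc3)c(OCc3ccccc3)c2)OCc2ccc(OCc3ccccc3)c(OCc3ccccc3)c2 | intermediate
16 | (±)-cis-fused 4,6-bis[3,4-bis(benzyloxy)phenyl]tetrahydro-1H,3H-furo[3,4-c]furan-1-one, C3/C4 cis, epimers at C2 and C5 (key-step product) | O=C4[C@@H]1[C@H](CO4)C(c2ccc(OCc3ccccc3)c(OCc3ccccc3)c2)OC1c2ccc(OCc3ccccc3)c(OCc3ccccc3)c2 | intermediate
17 | {2,5-bis[3,4-bis(benzyloxy)phenyl]oxolane-3,4-diyl}dimethanol, 3,4-cis, epimers at C2 and C5 | OC[C@@H]1[C@H](CO)C(c2ccc(OCc3ccccc3)c(OCc3ccccc3)c2)OC1c2ccc(OCc3ccccc3)c(OCc3ccccc3)c2 | intermediate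
18 | diacetate of 17, 3,4-cis, epimers at C2 and C5 | CC(=O)OC[C@@H]1[C@H](COC(C)=O)C(c2ccc(OCc3ccccc3)c(OCc3ccccc3)c2)OC1c2ccc(OCc3ccccc3)c(OCc3ccccc3)c2 | intermediate
19 | meso-(2R,3S,4R,5S)-{2,5-bis[3,4-bis(benzyloxy)phenyl]oxolane-3,4-diyl}dimethanediyl diacetate | CC(=O)OC[C@@H]1[C@H](COC(C)=O)[C@@H](c2ccc(OCc3ccccc3)c(OCc3ccccc3)c2)O[C@H]1c2ccc(OCc3ccccc3)c(OCc3ccccc3)c2 | intermediate
20 | meso-(2R,3S,4R,5S)-{2,5-bis(3,4-dihydroxyphenyl)oxolane-3,4-diyl}dimethanediyl diacetate (CNP0416169.1) | CC(=O)OC[C@@H]1[C@H](COC(C)=O)[C@@H](c2ccc(O)c(O)c2)O[C@H]1c1ccc(O)c(O)c1 | target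

Total step count: 12. Longest linear sequence: 11 (steps 1–4 and 6–12; step 5 is a one-step side branch).

Steps most likely to fail

1. Step 8. Migration of the C4 hydrogen to the carbene carbon, or attack of the carbene on the neighbouring electron-rich C5 aryl ring, may outrun the insertion, and the two C5 epimers may differ in this respect. The fallback sets out from 9 and 1, returns at 16, and makes the same C2–C3 bond by polar chemistry.
   - Aldehyde 1 is treated with trimethyl orthoformate and catalytic TsOH to give 3,4-bis(benzyloxy)benzaldehyde dimethyl acetal F1.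
   - PPTS-catalysed acetal exchange of excess F1 with alcohol 9 gives the mixed methyl acetal lactone F2.
   - LDA and TMSCl at −78 °C convert F2 into the lactone trimethylsilyl ketene acetal F3.
   - Catalytic TMSOTf at −78 °C ionises the acetal to the O1=C2 oxocarbenium ion, which C3 attacks. This is an intramolecular Mukaiyama-type addition of a ketene acetal to an acetal, the closure known from aryl-substituted furofuran rings.
   - The bicycle can again form only cis-fused, which gives 16, and C2 and C5 are left to step 11 as before.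

2. Step 11. The benzylic cation may be drained before equilibrium is reached. The possible drains are Friedel–Crafts closure onto the other aryl ring, proton loss to a styrene, and participation of an acetate. The fallback sets out from 18, returns at 20, and changes both the order of events and the nature of the ionising group.
   - The unequilibrated mixture 18 is hydrogenolysed first, under the conditions of step 12, to the C2/C5-epimeric tetraphenol diacetate F4.
   - The free para-hydroxyl groups then let the ring open through a protonated p-quinone methide under a trace of Brønsted acid (dilute TFA in MeCN, rt, under Ar). This is far milder than the Lewis acid needed for the benzyl ethers, and reclosure should funnel the mixture into 20.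

3. Step 6. Ionisation of the electron-rich secondary benzylic alcohol, migration of the lactone onto the C5 hydroxyl, or rearrangement of the imidate to the N-benzyl amide may compete with O-alkylation. The fallback sets out from 8 and 10, returns at 12, and bypasses 9 and 11.
   - Alcohol 10 is silylated (TMSCl, Et3N) to 3,4-bis(benzyloxy)benzyl trimethylsilyl ether F5.
   - Ketone 8 is then submitted to reductive etherification with F5 and Et3SiH under catalytic TMSOTf in CH2Cl2 at −78 °C.
   - The temperature is kept low and the reaction is quenched cold to limit re-ionisation and deoxygenation of the product.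
   - The C5 epimer mixture obtained in this way is equally acceptable.

Further compounds
F1 | step 8 | 3,4-bis(benzyloxy)benzaldehyde dimethyl acetal | COC(OC)c1ccc(OCc2ccccc2)c(OCc2ccccc2)c1
F2 | step 8 | (±)-4-{[3,4-bis(benzyloxy)phenyl]{[3,4-bis(benzyloxy)phenyl](methoxy)methoxy}methyl}dihydrofuran-2(3H)-one, epimers at C5 and the acetal carbon | O=C1OC[C@@H](C1)C(c2ccc(OCc3ccccc3)c(OCc3ccccc3)c2)OC(OC)c2ccc(OCc3ccccc3)c(OCc3ccccc3)c2
F3 | step 8 | trimethylsilyl ketene acetal of F2 (2-trimethylsilyloxy-4,5-dihydrofuran) | C[Si](C)(C)OC1=C[C@H](CO1)C(c2ccc(OCc3ccccc3)c(OCc3ccccc3)c2)OC(OC)c2ccc(OCc3ccccc3)c(OCc3ccccc3)c2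
F4 | step 11 | {2,5-bis(3,4-dihydroxyphenyl)oxolane-3,4-diyl}dimethanediyl diacetate, 3,4-cis, epimers at C2 and C5 | CC(=O)OC[C@@H]1[C@H](COC(C)=O)C(c2ccc(O)c(O)c2)OC1c1ccc(O)c(O)c1
F5 | step 6 | 3,4-bis(benzyloxy)benzyl trimethylsilyl ether | C[Si](C)(C)OCc1ccc(OCc2ccccc2)c(OCc2ccccc2)c1
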